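**Retrosynthetic overview**
1. Punaglandin 4 (17) ⇒ protected dienone 15 (acetonide off, then acetylation); the C7=C8 bond ⇒ aldol condensation of chloro-enone 8 (C8 enolate) with aldehyde 13.
2. Aldehyde 13 (C1–C7, with C5/C6) ⇒ (+)-2,3-O-isopropylidene-L-threitol 9 (from L-tartaric acid); C3–C4 bond by Giese addition to methyl acrylate.
3. Chloro-enone 8 ⇒ 4-hydroxy-4-octenylcyclopentenone 5 (epoxidation/HCl puts Cl on C10, then silylation).
4. Key step: the only ring (C8–C12) is closed by the 4π-conrotatory electrocyclization of a Piancatelli rearrangement of furfuryl alcohol 4, which delivers C9=O, C10=C11 and the C12 carbinol at once.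
5. Stereochemistry: C5/C6 are bought in 9 and 14Z in 1. C12 is formed racemic in the ring-forming step; the 12R series is isolated as a diastereomer after union with enantiopure 13. No external chirality source is used.

Assumption: prostanoid numbering is used (C1 = ester carbon, ring = C8–C12); the target is (5S,6S,7E,12R,14Z). Compounds 1, 3, 9 and 11 are taken as commercial.

---

**Ring fragment**

Step 1
Reactants: 1, (Z)-oct-2-en-1-ol
Product: 2, (Z)-1-bromooct-2-ene
Conditions: CBr4, PPh3, CH2Cl2, –20 → 0 °C
Reagents that add atoms: carbon tetrabromide, BrC(Br)(Br)Br (supplies Br)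
Why: Appel bromination is an SN2 displacement at the primary carbinol, so the Z-alkene is kept and allylic transposition is avoided.

Step 2
Reactants: 3, furfuryl alcohol; 2, (Z)-1-bromooct-2-ene
Product: 4, {5-[(2Z)-oct-2-en-1-yl]furan-2-yl}methanol
Conditions: 3, n-BuLi (2.1 equiv), THF, –78 → 0 °C; then 2, –78 °C → rt
Reagents that add atoms: none (all new atoms come from 2)
Why: O,C5-dilithiation of furfuryl alcohol followed by SN2 alkylation of the furyllithium with the primary allylic bromide leaves the Z geometry untouched.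

Step 3 (key step)
Reactants: 4
Product: 5, (±)-4-hydroxy-4-[(2Z)-oct-2-en-1-yl]cyclopent-2-en-1-one
Conditions: ZnCl2 (1 equiv), dioxane–H2O 1:1, pH ≈ 5–6, 90 °C (or microwave, 140 °C, 15 min)
Reagents that add atoms: water, O (becomes the C12 hydroxyl oxygen)
Why: Piancatelli rearrangement — ionization of the furfuryl alcohol, water attack at furan C5, ring-opening to the 1,4-dihydroxypentadienyl cation and conrotatory 4π-electrocyclization form the C8–C12 bond; C12 is created without facial bias, so 5 is racemic.

Step 4
Reactants: 5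
Product: 6, (±)-2,3-epoxy-4-hydroxy-4-[(2Z)-oct-2-en-1-yl]cyclopentan-1-one (epoxide diastereomers)
Conditions: 30% H2O2, NaOH (0.3 equiv), MeOH, –10 → 0 °C
Reagents that add atoms: hydrogen peroxide, OO
Why: Weitz–Scheffer nucleophilic epoxidation attacks only the electron-poor enone alkene, not the isolated Z-alkene; the epoxide configuration is irrelevant.

Step 5
Reactants: 6
Product: 7, (±)-2-chloro-4-hydroxy-4-[(2Z)-oct-2-en-1-yl]cyclopent-2-en-1-one
Conditions: conc. HCl, THF, 0 °C → rt
Reagents that add atoms: hydrogen chloride, Cl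
Why: chloride opens the α,β-epoxy ketone at C10 (C11 is neopentyl) and the β-hydroxy ketone dehydrates (E1cB) to the 2-chloroenone.

Step 6
Reactants: 7
Product: 8, (±)-2-chloro-4-[(2Z)-oct-2-en-1-yl]-4-[(trimethylsilyl)oxy]cyclopent-2-en-1-one
Conditions: TMSCl, imidazole, DMF, rt
Reagents that add atoms: chlorotrimethylsilane, C[Si](C)(C)Cl
Why: silylation of the tertiary alcohol so that LDA in step 10 deprotonates only C8.

**Side-chain fragment**

Step 7
Reactants: 9, (4S,5S)-2,2-dimethyl-1,3-dioxolane-4,5-dimethanol
Product: 10, [(4S,5R)-5-(iodomethyl)-2,2-dimethyl-1,3-dioxolan-4-yl]methanol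
Conditions: I2 (1.0 equiv), PPh3, imidazole, THF, 0 °C → rt; di-iodide and recovered 9 separated
Reagents that add atoms: iodine, II
Why: Appel-type iodination; 9 is C2-symmetric, so statistical mono-substitution gives one compound and the stereocentres are not touched (the descriptor change is only a CIP priority change).

Step 8
Reactants: 10; 11, methyl acrylate (5 equiv)
Product: 12, methyl 4-[(4S,5S)-5-(hydroxymethyl)-2,2-dimethyl-1,3-dioxolan-4-yl]butanoate
Conditions: Bu3SnH (1.3 equiv, syringe pump), AIBN, benzene, 80 °C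
Reagents that add atoms: none (carbons come from 11; H from Bu3SnH)
Why: Giese radical conjugate addition of the primary C4 radical to methyl acrylate builds C1–C3 in one step; the radical is not at a stereocentre and the free OH is tolerated.

Step 9
Reactants: 12
Product: 13, methyl 4-[(4S,5R)-5-formyl-2,2-dimethyl-1,3-dioxolan-4-yl]butanoate
Conditions: Dess–Martin periodinane, NaHCO3, CH2Cl2, 0 °C → rt; used crude
Reagents that add atoms: none
Why: mild Dess–Martin oxidation gives the α-alkoxy aldehyde without epimerization (the trans-dioxolane is also the thermodynamic isomer).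

**Union and endgame**

Step 10
Reactants: 8; 13
Product: 14, aldol adducts (mixture at C7, C8 and C12; C5/C6 fixed)
Conditions: 8, LDA (1.05 equiv), THF, –78 °C, 20 min; then 13, –78 °C, 15 min; NH4Cl quench
Reagents that add atoms: none
Why: directed aldol addition of the kinetic C8 lithium enolate (the only enolizable position) to the aldehyde; C7/C8 are destroyed in step 11, and both enantiomers of 8 react to give two diastereomeric C12 series.

Step 11
Reactants: 14
Product: 15, methyl (5S,6S,7E,12R,14Z)-10-chloro-5,6-(isopropylidenedioxy)-9-oxo-12-(trimethylsilyloxy)prosta-7,10,14-trien-1-oate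
Conditions: MsCl, Et3N, CH2Cl2, –20 → 0 °C; then DBU, 0 °C → rt; silica chromatography, then HPLC
Reagents that add atoms: none
Why: mesylation and E1cB elimination give the cross-conjugated dienone; the 7E/7Z and 12R/12S isomers are diastereomers and are separated here, and the 7E,12R isomer is carried on (at most about a quarter of the material).

Step 12
Reactants: 15
Product: 16, methyl (5S,6S,7E,12R,14Z)-10-chloro-5,6,12-trihydroxy-9-oxoprosta-7,10,14-trien-1-oate
Conditions: CSA (0.2 equiv), MeOH, rt
Reagents that add atoms: none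
Why: acid-catalysed methanolysis removes the TMS ether and the acetonide (transketalization); methanol as solvent suppresses δ-lactonization of the 5-hydroxy ester.

Step 13
Reactants: 16
Product: 17, punaglandin 4
Conditions: Ac2O, pyridine, 0 °C → rt (no DMAP)
Reagents that add atoms: acetic anhydride, CC(=O)OC(C)=O
Why: selective acetylation of the two secondary hydroxyls; the hindered tertiary C12–OH is not acylated under these conditions.

---

**Compound list**

1 | (Z)-oct-2-en-1-ol | CCCCC/C=C\CO | starting material
2 | (Z)-1-bromooct-2-ene | CCCCC/C=C\CBr | intermediate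
3 | furfuryl alcohol | OCc1ccco1 | starting material
4 | {5-[(2Z)-oct-2-en-1-yl]furan-2-yl}methanol | CCCCC/C=C\Cc1ccc(CO)o1 | intermediate
5 | (±)-4-hydroxy-4-[(2Z)-oct-2-en-1-yl]cyclopent-2-en-1-one | CCCCC/C=C\CC1(O)C=CC(=O)C1 | intermediate
6 | (±)-2,3-epoxy-4-hydroxy-4-[(2Z)-oct-2-en-1-yl]cyclopentan-1-one | CCCCC/C=C\CC1(O)CC(=O)C2OC12 | intermediate
7 | (±)-2-chloro-4-hydroxy-4-[(2Z)-oct-2-en-1-yl]cyclopent-2-en-1-one | CCCCC/C=C\CC1(O)C=C(Cl)C(=O)C1 | intermediate
8 | (±)-2-chloro-4-[(2Z)-oct-2-en-1-yl]-4-[(trimethylsilyl)oxy]cyclopent-2-en-1-one | CCCCC/C=C\CC1(O[Si](C)(C)C)C=C(Cl)C(=O)C1 | intermediate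
9 | (4S,5S)-2,2-dimethyl-1,3-dioxolane-4,5-dimethanol [(+)-2,3-O-isopropylidene-L-threitol] | OC[C@@H]1OC(C)(C)O[C@H]1CO | starting material
10 | [(4S,5R)-5-(iodomethyl)-2,2-dimethyl-1,3-dioxolan-4-yl]methanol | OC[C@@H]1OC(C)(C)O[C@H]1CI | intermediate
11 | methyl acrylate | C=CC(=O)OC | starting material
12 | methyl 4-[(4S,5S)-5-(hydroxymethyl)-2,2-dimethyl-1,3-dioxolan-4-yl]butanoate | OC[C@@H]1OC(C)(C)O[C@H]1CCCC(=O)OC | intermediate
13 | methyl 4-[(4S,5R)-5-formyl-2,2-dimethyl-1,3-dioxolan-4-yl]butanoate | O=C[C@@H]1OC(C)(C)O[C@H]1CCCC(=O)OC | intermediate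
14 | aldol adducts of 8 and 13 (C7, C8, C12 unassigned) | CCCCC/C=C\CC1(O[Si](C)(C)C)C=C(Cl)C(=O)C1C(O)[C@@H]2OC(C)(C)O[C@H]2CCCC(=O)OC | intermediate
15 | methyl (5S,6S,7E,12R,14Z)-10-chloro-5,6-(isopropylidenedioxy)-9-oxo-12-(trimethylsilyloxy)prosta-7,10,14-trien-1-oate | CCCCC/C=C\C[C@@]1(O[Si](C)(C)C)C=C(Cl)C(=O)/C1=C/[C@@H]2OC(C)(C)O[C@H]2CCCC(=O)OC | intermediate
16 | methyl (5S,6S,7E,12R,14Z)-10-chloro-5,6,12-trihydroxy-9-oxoprosta-7,10,14-trien-1-oate | CCCCC/C=C\C[C@@]1(O)C=C(Cl)C(=O)/C1=C/[C@H](O)[C@@H](O)CCCC(=O)OC | intermediate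
17 | punaglandin 4, methyl (5S,6S,7E,12R,14Z)-5,6-diacetoxy-10-chloro-12-hydroxy-9-oxoprosta-7,10,14-trien-1-oate | CCCCC/C=C\C[C@@]1(O)C=C(Cl)C(=O)/C1=C/[C@H](OC(C)=O)[C@H](CCCC(=O)OC)OC(C)=O | target

---

**Totals**
Total steps: 13. Longest linear sequence: 10 (steps 1–6, then 10–13); the side-chain branch is 3 steps (7–9).

**Three steps most likely to fail, with fallbacks**
1. Step 11 (with step 10): four isomers form (7E/7Z × 12R/12S). C12 is not set selectively, so the target isomer has to be separated from its 12-epimer and the 7Z isomers. Fallback: make the ring as a single enantiomer from the chiral pool. (R)-4-(TBSO)cyclopent-2-enone from D-tartaric acid, 1,2-addition of (Z)-oct-2-enylbarium anti to the silyloxy group (sets C12), desilylation and MnO2 oxidation give (S)-5. The aldol diastereomers can then be separated and eliminated stereospecifically (anti via mesylate; syn via DCC/CuCl) to favour 7E.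
2. Step 3: Piancatelli rearrangement of a primary, 5-alkyl furfuryl alcohol is slow and competes with polymerization. Fallback: build the same ring by aldol instead — oxidative opening of 2-methyl-5-[(Z)-oct-2-enyl]furan (NBS, NaHCO3, aqueous acetone) to the (Z)-ene-1,4-dione, then Na2CO3-mediated intramolecular aldol to 5.
3. Steps 4–5: the tertiary aldol unit is exposed to base (retro-aldol) and then strong acid during chlorination. Fallback: carry chlorine through the rearrangement — prepare (3-chloro-5-octenylfuran-2-yl)methanol from 3-chlorofuran (LDA/DMF, NaBH4, then the step-2 alkylation) and rearrange it directly to 7.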